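The readings of the north-east run showed strength falling by a factor of 2.77, where by strength I mean the rate of making product divided by mean substrate and mean coupling partner, compared between the interval up to 4.00 min and the interval from 12.0 min to 20.0 min.

common to all: substrate 26 mM; free catalyst 23 µM

| flask | coupling partner | remark |
|---|---|---|
| north-east | 21 mM | run made earlier |
| south-east | 47 mM | run made earlier |
| flask | 31.2 mM |  |

| run | time / min | product / % | substrate / % |
|---|---|---|---|
| north-east | 4.00 | 10.3 | 60.7 |
| north-east | 12.0 | 16.8 | 35.3 |
| north-east | 20.0 | 19.1 | 24.6 |
| north-east | 30.0 | 20.8 | 18.4 |
| north-east | 50.0 | 22.2 | 12.1 |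
| south-east | 4.00 | 22.6 | 53.1 |
| south-east | 12.0 | 34.7 | 28.2 |
| south-east | 20.0 | 38.9 | 19.1 |
| south-east | 30.0 | 40.3 | 12.1 |
| south-east | 50.0 | 43.8 | 7.5 |

(scatter of a reading: 0.5 percentage points)

* factor on the rate of making product when 50% of the substrate are converted if free catalyst is charged twice over
* factor on the rate when 50% of the substrate are converted if free catalyst is charged at 120 µM instead

- the earlier runs were read with a standard deviation of 0.5 percentage points
- no earlier run changes the charge of free catalyst; that part of a forecast is a guess

I first asked what shape that fall had. If strength goes as 1/(1 + t/τ), the two interval midpoints give τ = 5.89 min, the fading time, at which strength stands at 0.5 of its start. The interval from 30.0 min to 50.0 min read a fall of 5.47; this reciprocal form gives 5.81, while an exponential through the same intervals gives 15.9, which is more than that reading, so I kept the reciprocal form. It describes catalyst lost in pairs, so I guessed that τ shrinks in step with the charge, since no run tests this.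

Next I asked when to look. Interpolating reciprocal substrate puts 50% conversion at 6.38 min in the north-east run and 4.56 min in the south-east run, hence 5.67 min in the flask. At that time my reciprocal form left a strength of 0.510 of its start, and in that form this number is also the apparent order in catalyst at fixed time. Holding that time, I reckoned 1.34 for twice the charge and 1.70 at 120 µM.

The forecast gave more: 1.9 (1.35 to 2.4) and 4.6 (2.2 to 7), with the ground: “the rate at fixed conversion probably scales close to the catalyst charge”.

The flask gives 1.39 for twice the charge and 2.13 at 120 µM, and with twice the free catalyst the time to 50% conversion became 0.823 of its value.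

    substrate + coupling partner + free catalyst → product + free catalyst, rate k1*[substrate]*[coupling partner]*[free catalyst]/(1 + ([substrate]/sat1)) (0.0753 M, k = 1.28 × 10⁵ /M²/min)
    2 substrate → homo dimer (k = 2.25 /M/min)
    2 free catalyst → spent catalyst (k = 4620 /M/min)

Put to the flask at 20.0 min, the fading time gives 22.8% of the free catalyst charged, and the flask then held 19.0%.

(The data were generated by integration on assumed constants.)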